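Read at 40.0 s, the summer flask shows 0% of each product against a scatter of 0.5 percentage points, so no excess can be read from it at that time.

| setting | summer | autumn | flask |
|---|---|---|---|
| left-handed substrate | 0.50 M | 0.25 M | 0.50 M |
| right-handed substrate | 0.50 M | 0.25 M | 0.50 M |
| gas | 200 mM (held) | 200 mM (held) | 200 mM (held) |
| remark | the very flask that is asked about, followed so far | run made earlier |  |
| time |  |  | 6.0 min |

summer run (percent of the left-handed substrate and right-handed substrate together charged)

| time / s | left-handed product / % | right-handed product / % |
|---|---|---|
| 10.0 | 0.4 | 0.3 |
| 12.0 | 0 | 0.1 |
| 20.0 | 0 | 0 |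
| 30.0 | 0 | 0.4 |
| 40.0 | 0 | 0 |
| 60.0 | 0 | 0 |

autumn run (percent of the left-handed substrate and right-handed substrate together charged)

| time / min | left-handed product / % | right-handed product / % |
|---|---|---|
| 0.833 | 0.1 | 0.3 |
| 1.50 | 0.7 | 0.6 |
| 2.50 | 1.5 | 1.0 |
| 3.00 | 2.0 | 1.3 |
| 4.00 | 3.3 | 1.8 |
| 5.00 | 4.5 | 1.3 |
| 6.00 | 4.4 | 2.5 |

(each reading ± 0.5 percentage points)

1. excess of left-handed product over right-handed product in the product at 40 s
2. excess of left-handed product over right-handed product in the product at 6.0 min
3. part of the left-handed substrate and right-handed substrate charged together that has reacted at 6.0 min

- reagent is single-handed; left-handed substrate and right-handed substrate are mirror images of each other, charged as a racemate, each of them at the stated concentration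
- at the start none of reagent is dissolved
- steps that have been proposed: right-handed substrate <-> achiral form; achiral form -> waste; reagent + right-handed substrate -> right-handed product; reagent + left-handed substrate -> left-handed product; left-handed product <-> right-handed product; reagent <-> dormant form; left-handed substrate <-> achiral form; gas <-> reagent
- what has gone into achiral form counts as reacted
- an excess is below zero if the other one leads
- the handed part of reagent does not stay in what it makes, so the products of the two hands are mirror images too

The reagent starts at none, and its balance is what the gas feeds in less what goes into product and into the dormant form. The autumn readings lie within scatter at 0.833 min and then climb. Both flasks hold the same gas, so we take the reagent to rise alike in both and carry the autumn percentages over to the summer flask. Autumn's left-handed product reaches 4.4% of both substrates at 6.00 min, which is 8.80% of its own hand. The time in which left-handed substrate would halve at that mean pace into left-handed product is 47.3 min; we call it the product half-life.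

This is longer than the 6.0 min asked about, so we expect about 6.90% of the charge in the two products. The autumn readings from 4.00 min on give an excess near 37.1%, which we take for both times. Anything reacted beyond that passes unseen through the achiral form, so the substrates are what to watch.

The forecast gives 30% and 30% for the excess and 5% reacted, holding that “conversion is too low for substrate depletion to matter much”. The flask gives 43.2%, 33.0% and 23.5%.

    right-handed substrate ⇌ achiral form (K = 0.560, k = 0.00108 s⁻¹)
    achiral form → waste (k = 4.52 × 10⁻⁴ s⁻¹)
    reagent + right-handed substrate → right-handed product (k = 0.00755 L mol⁻¹ s⁻¹)
    reagent + left-handed substrate → left-handed product (k = 0.0196 L mol⁻¹ s⁻¹)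
    left-handed product ⇌ right-handed product (k = 9.04 × 10⁻⁴ s⁻¹)
    reagent ⇌ dormant form (K = 59.0, k = 0.00191 s⁻¹)
    left-handed substrate ⇌ achiral form (K = 0.560, k = 0.00108 s⁻¹)
    gas ⇌ reagent, rate k8*(csat - [reagent]) (kL = 0.00116 s⁻¹)

At 6.00 min the flask keeps 75% of its left-handed substrate, a pace with a half-life of 14.2 min, shorter than the product half-life of 47.3 min. At 1.86 min the forward step into achiral form has a half-life of 11 min for left-handed substrate against 48 min for the step into left-handed product, a rate 4.5 times as high, and at 6.00 min the achiral form stands at 16.5%.

The runs were generated by integration for an exercise, noise included.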